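## Structural features

- The target is a diaryl ether without any stereocentre. Ring A is a pentasubstituted phenol (C1–OH, C2–O‑aryl, C3–Br, C4–Cl, C5–Br, only C6–H). Ring B is a 2,4‑dibromophenyl group (C1'–O, C2'–Br, C4'–Br) joined to ring A through the single ether oxygen.
- There are no chains and no neighbouring stereocentres, so the problem is purely regiochemical: five halogens of two kinds on two rings, and a contiguous O, O, Br, Cl, Br array on ring A.
- The ether oxygen is flanked on ring A by the hydroxyl and a bromine and on ring B by a bromine. Direct O–aryl bond formation would therefore need a hindered, electron‑poor phenoxide or substitution at a crowded carbon.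
- The fragile elements are the four C–Br bonds (halogen–metal exchange, insertion of low‑valent metals, reduction) and the ortho‑hydroxy diaryl ether with an ortho' bromine. The latter can close to a brominated dibenzo‑p‑dioxin or undergo Smiles migration under hot base or copper, so such conditions are avoided, also on safety grounds.
- The feature exploited is a latent twofold symmetry. Without the C4 chlorine and the C1 hydroxyl, both rings are the same 2,4‑dibromophenyl unit as seen from the ether oxygen. C1 of ring A and C6' of ring B are then the two free ortho carbons, and a single carbonyl carbon can bridge them in a symmetric tetrabromoxanthone.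
- Oxygen insertion between C1 and that carbonyl carbon creates the C1–O bond of the phenol, and the bridge carbon later leaves C6' as a carboxyl group.
- Atom‑by‑atom mapping confirms the plan: the bromines ortho and para to the ring oxygen of the ketone become C3/C5 and C2'/C4', and the new hydroxyl lies meta to both ring A bromines with C4 para to it. No structure in the plan needs correction.

## Logic of the disconnections

**10 ⇒ 8 + 9.** The C4–Cl bond is cut. C4 is the only position para to the hydroxyl, so the chlorine can be introduced last by electrophilic substitution. Its removal leaves a tetrabromide in which both rings carry the same bromine pattern relative to the ether oxygen. The forward step must prefer C4 (between two bromines) over C6 (ortho to the hydroxyl), prefer ring A over ring B, and stop after one chlorine.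

**8 ⇒ 7.** The C6'–H bond is replaced by C6'–CO2H. The carboxyl is the remnant of a one‑carbon bridge, so this reveals that C6' was once bonded to carbon. The forward step must remove CO2 without touching four C–Br bonds and without ionising the phenol at high temperature.

**7 ⇒ 6.** The carboxyl carbon is rejoined to the C1 oxygen as an aryl ester. This turns two separate rings into one tricycle in which ring A and ring B are held by two bridges. The forward step only needs a mild acyl–oxygen cleavage.

**6 ⇒ 4 (through 5).** The ester oxygen is excised, so that C1 is bonded directly to the carbonyl carbon. In the forward sense the C1–O bond is made by a carbon‑to‑oxygen shift. The gain is large: the phenol oxygen no longer has to be introduced by C–O coupling at a crowded site, and the precursor is a twofold‑symmetric ketone. The demand is that a peracid adds to a poorly electrophilic diaryl ketone, that an electron‑poor aryl group migrates, and that insertion happens only once.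

**4 ⇒ 1 + 2 (through 3).** Four C–Br bonds are cut. The bromines sit exactly where the ring oxygen (ortho, para) and the carbonyl (meta) both direct. This leads back to a commercial tricycle and a commercial bromine donor. The forward step must brominate a deactivated ketone exhaustively at four positions and no further.

## Other disconnections considered

**Alternative 1:** aryne coupling of a fully halogenated ring A phenol.

- **Cut:** the ether bond O–C1' and the C2'–Br bond, so that ring B enters as an aryne.
- **Forward key step:** fluoride releases the aryne from A1 (2‑(trimethylsilyl)phenyl triflate). The potassium phenoxide of A2 (4,6‑dibromo‑5‑chloro‑2‑methoxyphenol) adds, and the resulting ortho aryl anion is intercepted by an electrophilic bromine donor to give A3. Bromination para to the ether oxygen of ring B (to A4) and O‑demethylation would finish the synthesis.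
- **In favour:** the chlorine is fixed in A2 from the start, and A2 should be available in one step by hydroxyl‑directed dibromination of a commercial chloro precursor. On chlorine regiochemistry this plan is better than the chosen one. Aryne insertion into phenol O–H bonds is a well‑known reaction type, so the key step is arguably better precedented. The step count of about four is equal or slightly shorter.
- **Against:** the phenoxide of A2 is electron‑poor and flanked by methoxy and bromine, so addition to the aryne should be slow. The three‑component capture must compete with protonation of the aryl anion and with direct attack of phenoxide or fluoride on the bromine donor. A later electrophilic bromination is still needed at C4', where C6 of ring A (ortho to the methoxy group) is an open competitor. A Lewis‑acid demethylation is added at the end.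
- **Comparison:** structurally, this plan must form the hindered diaryl ether bond intermolecularly, whereas the chosen plan inherits that bond from 1 and is better on this point. Mechanistically, an anionic three‑component capture is set against a cationic 1,2‑shift, and both key steps carry real uncertainty. Step economy is comparable.

**Alternative 2:** de novo construction of ring A by cycloaddition.

- **Cut:** bonds C2–C3 and C1–C6 of ring A, which is assembled from two fragments.
- **Forward key step:** pyranone A5 (3,5‑dibromo‑4‑chloro‑2H‑pyran‑2‑one) and the alkynyl boronate A6 undergo a Diels–Alder addition and a decarboxylative cycloreversion in a hot aromatic solvent to give the aryl boronate A7. Oxidation of the C–B bond would then give 10.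
- **In favour:** all five halogens and the ether are in place before the ring is formed, so no late electrophilic substitution is needed. On regiochemical certainty of the halogen pattern this plan is better than the chosen one, provided the cycloaddition orients correctly. The polarity is matched: the boron‑bearing alkyne carbon is the nucleophilic end of the ynol ether and pairs with the electrophilic C6 of A5. The endgame from A5 and A6 is only two steps, which is shorter than the chosen route on paper.
- **Against:** neither A5 nor A6 can be bought. A6 is an aryl ynol ether boronate, a thermally delicate class, and its preparation through an aryloxyacetylide and an organolithium base clashes with the two aryl bromines. A5 needs its own multistep synthesis. The cycloaddition must form a hexasubstituted benzene with the aryloxy group next to a bromine, at a temperature at which A6 may not survive.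
- **Comparison:** structurally, this plan builds a ring and the chosen plan edits existing rings. Mechanistically, regiochemistry rests on orbital polarisation in a pericyclic step, whereas in the chosen plan symmetry removes the question. In step economy the chosen plan is shorter overall once fragment syntheses are counted, at five steps from a commodity tricycle.

**Alternative 3:** amine‑directed bromination and replacement of nitrogen by chlorine.

- **Cut:** four C–Br bonds at once, with the C4–N bond later exchanged for C4–Cl.
- **Forward key step:** A8 (4‑amino‑2‑phenoxyphenyl methanesulfonate) takes four equivalents of bromine in a carboxylic acid solvent to give A9. A Sandmeyer chlorination (to A10) and cleavage of the sulfonate would then give 10.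
- **In favour:** every reaction is of a classical type, so on precedent this plan is better than the chosen one. The amine fixes both flanking bromines and the later chlorine at C4 without ambiguity, which is also better than the final chlorination of the chosen plan. The sulfonate tempers the ring A oxygen so that nitrogen governs that ring.
- **Against:** A8 must first be made in about three steps (nitration, sulfonylation, reduction) from a commercial hydroxy diaryl ether, with a regiochemical question of its own in the nitration. In the key step six open positions must be told apart kinetically in one pot: ring B has to stop at the 2,4‑dibromo stage with C6' free, C6 of ring A must stay free, and C3 lies between nitrogen and the aryloxy group. The aniline is sensitive to oxidation by bromine. The final sulfonate cleavage needs hydroxide on a substrate with an ortho' bromine.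
- **Comparison:** structurally, both plans install the halogens by electrophilic substitution, but this one relies on rate differences where the chosen plan relies on symmetry. Mechanistically, this plan is the more secure. In step economy it is about six steps against five.

Key step: step 2

Remark on the chemistry: ring A is numbered from the hydroxyl carbon (C1–OH, C2–O‑aryl, C3–Br, C4–Cl, C5–Br, C6–H) and ring B from the ether carbon (C1'–O, C2'–Br, C4'–Br, C6'–H). CF3CO3H is assumed to be prepared in the flask because it is not a storable reagent.

## Route

Step 1
Reactants: 1 xanthone (9H‑xanthen‑9‑one); 2 N‑bromosuccinimide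
Product: 4 2,4,5,7‑tetrabromo‑9H‑xanthen‑9‑one, via 2,7‑dibromoxanthone 3 (not isolated)
Conditions: NBS (4.4 equiv, in portions), conc. H2SO4, rt to 60 °C; pour onto ice, recrystallise
Reagents that add atoms: N‑bromosuccinimide, O=C1CCC(=O)N1Br
Why: Electrophilic aromatic bromination with NBS in concentrated H2SO4, a known method for deactivated arenes; each ring should react first para and then ortho to the ring oxygen, positions that are also meta to the carbonyl, so both directing effects coincide and the twofold‑symmetric tetrabromide is expected, with 3 as the first intermediate.

Step 2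
Reactants: 4 2,4,5,7‑tetrabromo‑9H‑xanthen‑9‑one
Product: 6 2,4,6,8‑tetrabromo‑11H‑dibenzo[b,e][1,4]dioxepin‑11‑one, via Criegee adduct 5 (not isolated)
Conditions: (CF3CO)2O, urea·H2O2, CF3CO2H/CH2Cl2, 0 °C to 40 °C; Na2SO3 quench
Reagents that add atoms: trifluoroperacetic acid, O=C(OO)C(F)(F)F
Why: Proposed new method: Baeyer–Villiger oxidation of a xanthone to a dibenzodioxepinone has not been shown; the closest known reaction type is the peracid Baeyer–Villiger ring expansion of fluorenones to dibenzopyranones and the oxidation of benzophenones to aryl benzoates with CF3CO3H. Acid activates the carbonyl of 4, the peracid adds to C9 to give the tetrahedral Criegee adduct 5, and the aryl carbon antiperiplanar to the O–O bond shifts from carbon to oxygen while trifluoroacetate leaves. The new ring is therefore not closed end to end: the six‑membered pyranone is widened to the seven‑membered lactone by a 1,2‑aryl shift, that is, by insertion of oxygen into the C1–C(=O) bond. No stereocentre is created, so no stereocontrol element is required. The only selectivity needed is a single insertion: the twofold symmetry of 4 makes the two possible migrating carbons identical, and the ester product is much less electrophilic than the ketone and should not react again. The ether oxygen ortho to the migrating carbon stabilises the electron‑deficient transition state, and the four bromines reduce the hydroxyxanthylium‑type stabilisation that makes the parent ketone unreactive. Because the same bromines lower migratory aptitude, the strongest common peracid is used in an unbuffered acidic medium; the C–Br bonds and the deactivated rings should be inert to it.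

Step 3
Reactants: 6 2,4,6,8‑tetrabromo‑11H‑dibenzo[b,e][1,4]dioxepin‑11‑one
Product: 7 3,5‑dibromo‑2‑(2,4‑dibromo‑6‑hydroxyphenoxy)benzoic acid
Conditions: LiOH·H2O (3 equiv), THF/H2O, 0 °C to rt; then cold 1 M HCl to pH 2
Reagents that add atoms: lithium hydroxide (hydroxide supplies the carboxyl oxygen), [Li+].[OH-]
Why: Saponification of an aryl ester by addition–elimination at the acyl carbon, with the ring A phenoxide, acidified by two bromines, as a good leaving group; aryl bromides and the diaryl ether should be untouched at room temperature, and cold acidification avoids relactonisation.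

Step 4
Reactants: 7 3,5‑dibromo‑2‑(2,4‑dibromo‑6‑hydroxyphenoxy)benzoic acid
Product: 8 3,5‑dibromo‑2‑(2,4‑dibromophenoxy)phenol
Conditions: Ag2CO3 (10 mol%), AcOH (5 mol%), DMSO, 120 °C, N2, dark
Reagents that add atoms: none
Why: Silver‑catalysed protodecarboxylation of an ortho‑substituted benzoic acid: the silver carboxylate loses CO2, assisted by the ortho aryloxy oxygen, and the carbon–silver bond is protonated by the substrate acid; monovalent silver does not insert into C–Br bonds, and since the medium stays acidic the phenol remains un‑ionised, which should suppress Smiles migration and ring closure onto C2'.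

Step 5
Reactants: 8 3,5‑dibromo‑2‑(2,4‑dibromophenoxy)phenol; 9 sulfuryl chloride
Product: 10 3,5‑dibromo‑4‑chloro‑2‑(2,4‑dibromophenoxy)phenol (target)
Conditions: SO2Cl2 (1.05 equiv), Ph2S (5 mol%), AlCl3 (5 mol%), CH2Cl2, 0 °C to rt
Reagents that add atoms: sulfuryl chloride, O=S(=O)(Cl)Cl
Why: Electrophilic aromatic chlorination of a phenol with SO2Cl2 under sulfide/Lewis‑acid catalysis, a system known to favour para attack; C4 is the only para position, related 3,5‑disubstituted phenols such as 3,5‑dimethylphenol are chlorinated between the two flanking groups, ring B has no free hydroxyl and is deactivated by two bromines, and one equivalent at low temperature limits attack at C6.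

## Compound list

1 | xanthone (9H‑xanthen‑9‑one) | O=C1c2ccccc2Oc2ccccc12 | starting material
2 | N‑bromosuccinimide | O=C1CCC(=O)N1Br | starting material
3 | 2,7‑dibromo‑9H‑xanthen‑9‑one | O=C1c2cc(Br)ccc2Oc2ccc(Br)cc21 | intermediate (not isolated)
4 | 2,4,5,7‑tetrabromo‑9H‑xanthen‑9‑one | O=C1c2cc(Br)cc(Br)c2Oc2c(Br)cc(Br)cc21 | intermediate
5 | 2,4,5,7‑tetrabromo‑9‑hydroxy‑9H‑xanthen‑9‑yl trifluoroperacetate (Criegee adduct) | OC1(OOC(=O)C(F)(F)F)c2cc(Br)cc(Br)c2Oc2c(Br)cc(Br)cc21 | intermediate (not isolated)
6 | 2,4,6,8‑tetrabromo‑11H‑dibenzo[b,e][1,4]dioxepin‑11‑one | O=C1Oc2cc(Br)cc(Br)c2Oc2c(Br)cc(Br)cc21 | intermediate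
7 | 3,5‑dibromo‑2‑(2,4‑dibromo‑6‑hydroxyphenoxy)benzoic acid | OC(=O)c1cc(Br)cc(Br)c1Oc1c(O)cc(Br)cc1Br | intermediate
8 | 3,5‑dibromo‑2‑(2,4‑dibromophenoxy)phenol | Oc1cc(Br)cc(Br)c1Oc1ccc(Br)cc1Br | intermediate
9 | sulfuryl chloride | O=S(=O)(Cl)Cl | starting material
10 | 3,5‑dibromo‑4‑chloro‑2‑(2,4‑dibromophenoxy)phenol | Oc1cc(Br)c(Cl)c(Br)c1Oc1ccc(Br)cc1Br | target

## Step count and least certain steps

Total step count: 5. Longest linear sequence: 5 steps (1 → 4 → 6 → 7 → 8 → 10). Step 3 is regarded as reliable.

**Step 2 (key step, Proposed new method).**
- **Risk:** the peracid may fail to add to the carbonyl, which in acid is stabilised as a hydroxyxanthylium‑type cation. Alternatively the Criegee adduct may revert instead of rearranging because both aryl groups are electron‑poor. Forcing the reaction could lead to oxidative degradation of the rings.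
- **Fallback (known chemistry, from 4 back to 7):** nitrogen is inserted instead of oxygen and then exchanged for oxygen.
  - A Schmidt reaction of 4 (NaN3, CF3SO3H, CHCl3, 0 °C to rt, with precautions for hydrazoic acid) should give the lactam 2,4,6,8‑tetrabromodibenzo[b,f][1,4]oxazepin‑11(10H)‑one F1. Symmetry again makes the choice of migrating group irrelevant.
  - N‑Acylation (Boc2O, DMAP, MeCN) should give the imide tert‑butyl 2,4,6,8‑tetrabromo‑11‑oxodibenzo[b,f][1,4]oxazepine‑10(11H)‑carboxylate F2.
  - LiOH in THF/H2O should open the activated ring carbonyl to 3,5‑dibromo‑2‑{2,4‑dibromo‑6‑[(tert‑butoxycarbonyl)amino]phenoxy}benzoic acid F3.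
  - CF3CO2H should remove the carbamate to give 2‑(2‑amino‑4,6‑dibromophenoxy)‑3,5‑dibromobenzoic acid F4.
  - Diazotisation (NaNO2, aqueous H2SO4, 0 °C) and hydroxydediazoniation (Cu2O, Cu(NO3)2, H2O, rt) should then deliver 7. Capture of the aryl cation by the neighbouring carboxylate would give 6, which step 3 converts into 7. Both ortho positions of ring B are substituted, so Pschorr closure to a dibenzofuran is blocked.

**Step 5.**
- **Risk:** poor site selectivity, with chlorination at C6 (ortho to the hydroxyl and less crowded) competing with C4 (between two bromines), and over‑chlorination once both sites are activated.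
- **Fallback (from 8 back to 10):** the para position is secured through nitrogen.
  - Azo coupling of the phenoxide of 8 with diazotised sulfanilic acid (aqueous NaOH, 0 °C) should occur para to the oxygen and give 4‑{(E)‑[2,6‑dibromo‑3‑(2,4‑dibromophenoxy)‑4‑hydroxyphenyl]diazenyl}benzenesulfonic acid F9.
  - Reductive cleavage with Na2S2O4 should give 4‑amino‑3,5‑dibromo‑2‑(2,4‑dibromophenoxy)phenol F10.
  - A Sandmeyer chlorination (t‑BuONO, CuCl2, MeCN, 0 to 60 °C) should convert F10 into 10.

**Step 4.**
- **Risk:** slow decarboxylation of a benzoic acid with only one ortho substituent, so that prolonged heating is needed. Partial ionisation of the phenol near the end could then allow Smiles migration of ring B between the two ring A oxygens, or ring closure with loss of bromide.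
- **Fallback (from 7 back to 8):** the carbon is removed as CO instead of CO2.
  - BH3·THF should reduce the acid to 3,5‑dibromo‑2‑[2,4‑dibromo‑6‑(hydroxymethyl)phenoxy]phenol F7.
  - MnO2 in CH2Cl2 should oxidise the benzylic alcohol to 3,5‑dibromo‑2‑(2,4‑dibromo‑6‑hydroxyphenoxy)benzaldehyde F8.
  - Tsuji–Wilkinson decarbonylation with stoichiometric RhCl(PPh3)3 in refluxing toluene should give 8 under neutral conditions.

**Step 1.**
- **Risk:** incomplete bromination. In H2SO4 the ketone is O‑protonated and strongly deactivated, so the reaction may stall after the two para positions, or require temperatures at which sulfonation competes.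
- **Fallback (from 2 back to 4):** the pyranone ring is closed after the halogens are in place.
  - Brominating agent 2 is applied not to 1 but to bought‑in bis(2‑hydroxyphenyl)methanone F5 (4 equiv of 2, MeCN, rt). Hydroxyl (ortho, para) and carbonyl (meta) direct to the same carbons, so bis(3,5‑dibromo‑2‑hydroxyphenyl)methanone F6 is expected.
  - Thermal cyclodehydration of F6 (water, sealed vessel, about 200 °C), the classical closure of 2,2'‑dihydroxybenzophenones, should then give 4.

## Further compounds

F1 | step 2 | 2,4,6,8‑tetrabromodibenzo[b,f][1,4]oxazepin‑11(10H)‑one | O=C1Nc2cc(Br)cc(Br)c2Oc2c(Br)cc(Br)cc21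
F2 | step 2 | tert‑butyl 2,4,6,8‑tetrabromo‑11‑oxodibenzo[b,f][1,4]oxazepine‑10(11H)‑carboxylate | CC(C)(C)OC(=O)N1C(=O)c2cc(Br)cc(Br)c2Oc2c(Br)cc(Br)cc21
F3 | step 2 | 3,5‑dibromo‑2‑{2,4‑dibromo‑6‑[(tert‑butoxycarbonyl)amino]phenoxy}benzoic acid | CC(C)(C)OC(=O)Nc1cc(Br)cc(Br)c1Oc1c(Br)cc(Br)cc1C(=O)O
F4 | step 2 | 2‑(2‑amino‑4,6‑dibromophenoxy)‑3,5‑dibromobenzoic acid | Nc1cc(Br)cc(Br)c1Oc1c(Br)cc(Br)cc1C(=O)O
F5 | step 1 | bis(2‑hydroxyphenyl)methanone (bought in) | O=C(c1ccccc1O)c1ccccc1O
F6 | step 1 | bis(3,5‑dibromo‑2‑hydroxyphenyl)methanone | O=C(c1cc(Br)cc(Br)c1O)c1cc(Br)cc(Br)c1O
F7 | step 4 | 3,5‑dibromo‑2‑[2,4‑dibromo‑6‑(hydroxymethyl)phenoxy]phenol | OCc1cc(Br)cc(Br)c1Oc1c(O)cc(Br)cc1Br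
F8 | step 4 | 3,5‑dibromo‑2‑(2,4‑dibromo‑6‑hydroxyphenoxy)benzaldehyde | O=Cc1cc(Br)cc(Br)c1Oc1c(O)cc(Br)cc1Br
F9 | step 5 | 4‑{(E)‑[2,6‑dibromo‑3‑(2,4‑dibromophenoxy)‑4‑hydroxyphenyl]diazenyl}benzenesulfonic acid | O=S(=O)(O)c1ccc(/N=N/c2c(Br)cc(O)c(Oc3ccc(Br)cc3Br)c2Br)cc1
F10 | step 5 | 4‑amino‑3,5‑dibromo‑2‑(2,4‑dibromophenoxy)phenol | Nc1c(Br)cc(O)c(Oc2ccc(Br)cc2Br)c1Br
A1 | alternative 1 | 2‑(trimethylsilyl)phenyl trifluoromethanesulfonate | C[Si](C)(C)c1ccccc1OS(=O)(=O)C(F)(F)F
A2 | alternative 1 | 4,6‑dibromo‑5‑chloro‑2‑methoxyphenol | COc1cc(Br)c(Cl)c(Br)c1O
A3 | alternative 1 | 1,3‑dibromo‑4‑(2‑bromophenoxy)‑2‑chloro‑5‑methoxybenzene | COc1cc(Br)c(Cl)c(Br)c1Oc1ccccc1Br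
A4 | alternative 1 | 1,3‑dibromo‑2‑chloro‑4‑(2,4‑dibromophenoxy)‑5‑methoxybenzene | COc1cc(Br)c(Cl)c(Br)c1Oc1ccc(Br)cc1Br
A5 | alternative 2 | 3,5‑dibromo‑4‑chloro‑2H‑pyran‑2‑one | O=C1OC=C(Br)C(Cl)=C1Br
A6 | alternative 2 | 2‑[(2,4‑dibromophenoxy)ethynyl]‑4,4,5,5‑tetramethyl‑1,3,2‑dioxaborolane | CC1(C)OB(C#COc2ccc(Br)cc2Br)OC1(C)C
A7 | alternative 2 | 2‑[3,5‑dibromo‑4‑chloro‑2‑(2,4‑dibromophenoxy)phenyl]‑4,4,5,5‑tetramethyl‑1,3,2‑dioxaborolane | CC1(C)OB(OC1(C)C)c1cc(Br)c(Cl)c(Br)c1Oc1ccc(Br)cc1Br
A8 | alternative 3 | 4‑amino‑2‑phenoxyphenyl methanesulfonate | CS(=O)(=O)Oc1ccc(N)cc1Oc1ccccc1
A9 | alternative 3 | 4‑amino‑3,5‑dibromo‑2‑(2,4‑dibromophenoxy)phenyl methanesulfonate | CS(=O)(=O)Oc1cc(Br)c(N)c(Br)c1Oc1ccc(Br)cc1Br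
A10 | alternative 3 | 3,5‑dibromo‑4‑chloro‑2‑(2,4‑dibromophenoxy)phenyl methanesulfonate | CS(=O)(=O)Oc1cc(Br)c(Cl)c(Br)c1Oc1ccc(Br)cc1Br
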